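C6–C7 Dieckmann route to CNP0150579.2 from an acyclic ynone triester

Numbering as in chromene: ring B is O1–C2–C3–C4–C4a–C8a and ring A is C4a–C5–C6–C7–C8–C8a. The enabling feature is that C4a is a triacylmethane carbon (bonded to C4=O, enol carbon C5 and C8a–O1) and that C5–C6–C7 is an enolised 1,3-diketone next to the quaternary, non-enolisable C8. This makes C6–C7 a Dieckmann bond, C4a–C5 an acyl-transfer bond and O1–C8a the oxa-Michael bond of an ynone.
Acid 21 <= methyl ester 20 <= acyclic ynone triester 18, in one flask. Ring B closes first (C4a–C5, then O1–C8a), then ring A closes by C6–C7.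
18 <= esterification of hydroxy ynone 17 with hemiester 16, which parks the future C5 acyl group on O1. 16 comes from desymmetrised 3-phenylglutaric anhydride and carries the benzylic centre.
17 <= lithium acetylide of alkyne ester 10 + Weinreb amide 14 (Evans syn aldol sets C2 and C3).
10 <= methyl acetoacetate + (R)-lavandulyl iodide + prenyl bromide. C8 is set by a Fráter–Seebach prenylation under control of a temporary carbinol centre, which is then oxidised and turned into the alkyne.
Key step: step 12

Assumption 1: (R)-(−)-lavandulol 1, the natural antipode, is bought as the single enantiomer; racemic material would first need a lipase resolution.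
Assumption 2: the quinidine-derived catalyst of step 9 is taken to select the same enantiotopic carbonyl as in 3-alkylglutaric anhydrides, which gives (S)-16. The quinine-derived (DHQ)2AQN gives the antipode if the sense turns out reversed.

Step 1
Reactants: 1 (R)-lavandulol
Product: 2 (R)-lavandulyl iodide
Conditions: I2, PPh3, imidazole, CH2Cl2, 0 °C to rt
Reagents that add atoms: iodine, II
Why: Appel-type iodination replaces the primary hydroxyl by SN2 at CH2, so the neighbouring stereocentre and both alkenes stay untouched.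

Step 2
Reactants: 2 (R)-lavandulyl iodide; 3 methyl acetoacetate
Product: 4 methyl (4S)-2-acetyl-7-methyl-4-(prop-1-en-2-yl)oct-6-enoate (C2 labile)
Conditions: NaH, 3 (1.5 equiv), THF–DMF, 0 °C; then 2, 60 °C
Reagents that add atoms: none
Why: Acetoacetic ester alkylation, in which the soft and weakly basic sodium enolate should substitute the beta-branched primary iodide rather than eliminate it; the new C2 centre is labile and of no consequence.

Step 3
Reactants: 4 methyl (4S)-2-acetyl-7-methyl-4-(prop-1-en-2-yl)oct-6-enoate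
Product: 5 methyl (4S)-2-[(1R)-1-hydroxyethyl]-7-methyl-4-(prop-1-en-2-yl)oct-6-enoate (both C2 epimers)
Conditions: H2 (4 bar), RuCl2[(R)-BINAP] (1 mol %), MeOH, 50 °C
Reagents that add atoms: none
Why: Noyori asymmetric hydrogenation of a beta-keto ester, in which the ester-chelated ketone is reduced on the face set by (R)-BINAP to the (R)-carbinol in both C2 epimers, while the unfunctionalised tri- and 1,1-disubstituted alkenes have no directing group and should stay.

Step 4
Reactants: 5 methyl (4S)-2-[(1R)-1-hydroxyethyl]-7-methyl-4-(prop-1-en-2-yl)oct-6-enoate; 6 prenyl bromide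
Product: 7 methyl (2S,4S)-2-[(1R)-1-hydroxyethyl]-7-methyl-2-(3-methylbut-2-en-1-yl)-4-(prop-1-en-2-yl)oct-6-enoate
Conditions: LiN(i-Pr)2 (2.3 equiv), THF, −78 to −10 °C; 6, DMPU, −78 to −20 °C; AcOH quench
Reagents that add atoms: none
Why: Fráter–Seebach alkylation, in which both C2 epimers converge on one lithium-chelated alkoxide–enolate dianion and prenyl bromide enters anti to the carbinol methyl group, which sets the quaternary carbon (future C8) as S; minor diastereomers can be removed by chromatography.

Step 5
Reactants: 7 methyl (2S,4S)-2-[(1R)-1-hydroxyethyl]-7-methyl-2-(3-methylbut-2-en-1-yl)-4-(prop-1-en-2-yl)oct-6-enoate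
Product: 8 methyl (2S,4S)-2-acetyl-7-methyl-2-(3-methylbut-2-en-1-yl)-4-(prop-1-en-2-yl)oct-6-enoate
Conditions: Dess–Martin periodinane, CH2Cl2, rt
Reagents that add atoms: none
Why: Dess–Martin oxidation removes the temporary carbinol centre under near-neutral conditions, and the quaternary alpha carbon cannot epimerise.

Step 6
Reactants: 8 methyl (2S,4S)-2-acetyl-7-methyl-2-(3-methylbut-2-en-1-yl)-4-(prop-1-en-2-yl)oct-6-enoate
Product: 10 methyl (2S,4S)-2-ethynyl-7-methyl-2-(3-methylbut-2-en-1-yl)-4-(prop-1-en-2-yl)oct-6-enoate, via enol phosphate 9 (not isolated)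
Conditions: LiN(i-Pr)2 (1.1 equiv), THF, −78 °C; ClP(O)(OEt)2, −78 °C to rt; LiN(i-Pr)2 (2.3 equiv), −78 °C to rt; AcOH quench
Reagents that add atoms: diethyl chlorophosphate, CCOP(=O)(Cl)OCC (its atoms stay in 9 only and leave again on the way to 10)
Why: Methyl ketone to terminal alkyne by kinetic enol phosphate formation and base-induced elimination; only the CH3 side can enolise and no allene can form, because the other alpha carbon is quaternary.

Step 7
Reactants: 11 (4S)-4-benzyl-3-propanoyl-1,3-oxazolidin-2-one; 12 acetaldehyde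
Product: 13 (4S)-4-benzyl-3-[(2S,3R)-3-hydroxy-2-methylbutanoyl]-1,3-oxazolidin-2-one
Conditions: Bu2BOTf, Et3N, CH2Cl2, −78 to 0 °C; 12, −78 to 0 °C; H2O2, MeOH, pH 7 buffer, 0 °C
Reagents that add atoms: none
Why: Evans syn aldol, in which the Z boron enolate reacts through a Zimmerman–Traxler chair on the face away from the benzyl group and gives the (2S,3R) syn adduct, which carries the future C3 and C2 in the cis relation of the target.

Step 8
Reactants: 13 (4S)-4-benzyl-3-[(2S,3R)-3-hydroxy-2-methylbutanoyl]-1,3-oxazolidin-2-one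
Product: 14 (2S,3R)-3-hydroxy-N-methoxy-N,2-dimethylbutanamide
Conditions: MeNH(OMe)·HCl, AlMe3, CH2Cl2, −10 °C to rt
Reagents that add atoms: N,O-dimethylhydroxylamine hydrochloride, CNOC.Cl
Why: Weinreb aminolysis by the aluminium amide, helped by the free beta-hydroxyl, cleaves the exocyclic imide carbonyl without epimerisation and releases the auxiliary.

Step 9
Reactants: 15 3-phenylglutaric anhydride
Product: 16 (3S)-5-methoxy-5-oxo-3-phenylpentanoic acid
Conditions: MeOH (10 equiv), (DHQD)2AQN (10 mol %), Et2O, −40 °C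
Reagents that add atoms: methanol, CO
Why: Cinchona-alkaloid-catalysed desymmetrising methanolysis of a prochiral cyclic anhydride, in which general-base activation of methanol by the quinuclidine nitrogen tells the two enantiotopic carbonyl groups apart and so sets the benzylic centre.

Step 10
Reactants: 10 methyl (2S,4S)-2-ethynyl-7-methyl-2-(3-methylbut-2-en-1-yl)-4-(prop-1-en-2-yl)oct-6-enoate; 14 (2S,3R)-3-hydroxy-N-methoxy-N,2-dimethylbutanamide
Product: 17 methyl (2S,4S)-2-[(4S,5R)-5-hydroxy-4-methyl-3-oxohex-1-yn-1-yl]-7-methyl-2-(3-methylbut-2-en-1-yl)-4-(prop-1-en-2-yl)oct-6-enoate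
Conditions: 14, i-PrMgCl (1.0 equiv), THF, −40 °C; 10, LiN(i-Pr)2 (1.05 equiv), THF, −78 °C; mix, −78 to −10 °C; AcOH quench at −78 °C
Reagents that add atoms: none
Why: Weinreb ketone synthesis, in which the hydroxyl is masked as its magnesium alkoxide and the lithium acetylide adds once to the amide to give a stable chelate that collapses to the ynone only on quench, while the hindered methyl ester is left alone in the cold.

Step 11
Reactants: 17 hydroxy ynone; 16 (3S)-5-methoxy-5-oxo-3-phenylpentanoic acid
Product: 18 acyclic ynone triester (17 acylated on the C5' hydroxyl by 16)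
Conditions: DCC, DMAP (10 mol %), CH2Cl2, 0 °C
Reagents that add atoms: none
Why: Steglich esterification parks the future C5 acyl group on the future O1; the low temperature and the small amount of DMAP are meant to hold back beta-elimination and premature ring closure.

Step 12
Reactants: 18 acyclic ynone triester
Product: 20 methyl ester of the target, via acyl-dihydropyranone diester 19 (not isolated)
Conditions: PBu3 (20 mol %), THF (0.02 M), 0 °C to rt; then LiN(SiMe3)2 (2.2 equiv), −78 to 0 °C; AcOH quench
Reagents that add atoms: none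
Why: Proposed new method: PBu3 adds to alkyne carbon C8a, the allenolate carbon C4a attacks the ester carbonyl parked on O1 through a six-membered transition state (O-to-C acyl transfer, C4a–C5), and the freed C2 alkoxide displaces the phosphine from C8a by addition–elimination to give 19, after which LiN(SiMe3)2 removes a C6 proton next to the new C5 ketone and this enolate attacks the C7 methyl ester (Dieckmann condensation, C6–C7) with loss of methoxide. The closest known reaction types are the phosphine-catalysed tandem acyl transfer–cyclisation of 2-acyloxyaryl ynones to 3-acylchromones, carried over here from a phenol ester to a secondary alkyl ester, and the Dieckmann closure of 3,5-dioxo esters with a quaternary alpha carbon to 2,2-dialkylcyclohexane-1,3,5-triones. Ring B closes in a 6-endo mode (6-endo-dig as seen from the ynone) and ring A in a 6-(enolendo)-exo-trig mode. No stereocentre is created: C8 and the lavandulyl carbon come from 10, C2 and C3 from 14 and the benzylic carbon from 16, and no bond to any of them changes. O1 must bind C8a and not C5, which is secured because only C8a carries the phosphonium leaving group; ynone-to-dienone isomerisation is blocked and C7 can act only as acceptor because C8 has no hydrogen. C3 must not be enolised: at −78 °C the secondary C6–H next to the twisted exocyclic ketone should be removed faster than the tertiary C3–H of the ring vinylogous ester, and 20 is stored at once as its delocalised enolate, in which C4 no longer acidifies C3–H.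

Step 13
Reactants: 20 methyl ester of the target
Product: 21 target acid CNP0150579.2
Conditions: LiOH, THF–H2O, 0 °C to rt; then 1 M HCl to pH 3
Reagents that add atoms: lithium hydroxide, [Li+].[OH-]
Why: Saponification of the only remaining ester; under these conditions the bicycle is present as its delocalised enolate, which should shield C3 from enolisation, C8a from hydroxide attack and the benzylic carbon from retro-Michael loss.

Compound list
1 | (R)-lavandulol, (2R)-5-methyl-2-(prop-1-en-2-yl)hex-4-en-1-ol | C=C(C)[C@@H](CC=C(C)C)CO | starting material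
2 | (R)-lavandulyl iodide, (3R)-3-(iodomethyl)-2,6-dimethylhepta-1,5-diene | C=C(C)[C@@H](CC=C(C)C)CI | intermediate
3 | methyl acetoacetate | CC(=O)CC(=O)OC | starting material
4 | methyl (4S)-2-acetyl-7-methyl-4-(prop-1-en-2-yl)oct-6-enoate, C2 labile | C=C(C)[C@@H](CC=C(C)C)CC(C(C)=O)C(=O)OC | intermediate
5 | methyl (4S)-2-[(1R)-1-hydroxyethyl]-7-methyl-4-(prop-1-en-2-yl)oct-6-enoate, both C2 epimers | C=C(C)[C@@H](CC=C(C)C)CC([C@@H](C)O)C(=O)OC | intermediate
6 | prenyl bromide, 1-bromo-3-methylbut-2-ene | CC(C)=CCBr | starting material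
7 | methyl (2S,4S)-2-[(1R)-1-hydroxyethyl]-7-methyl-2-(3-methylbut-2-en-1-yl)-4-(prop-1-en-2-yl)oct-6-enoate | C=C(C)[C@@H](CC=C(C)C)C[C@]([C@@H](C)O)(CC=C(C)C)C(=O)OC | intermediate
8 | methyl (2S,4S)-2-acetyl-7-methyl-2-(3-methylbut-2-en-1-yl)-4-(prop-1-en-2-yl)oct-6-enoate | C=C(C)[C@@H](CC=C(C)C)C[C@](C(C)=O)(CC=C(C)C)C(=O)OC | intermediate
9 | methyl (2S,4S)-2-{1-[(diethoxyphosphoryl)oxy]ethenyl}-7-methyl-2-(3-methylbut-2-en-1-yl)-4-(prop-1-en-2-yl)oct-6-enoate (enol phosphate) | C=C(C)[C@@H](CC=C(C)C)C[C@](C(=C)OP(=O)(OCC)OCC)(CC=C(C)C)C(=O)OC | intermediate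
10 | methyl (2S,4S)-2-ethynyl-7-methyl-2-(3-methylbut-2-en-1-yl)-4-(prop-1-en-2-yl)oct-6-enoate | C=C(C)[C@@H](CC=C(C)C)C[C@](C#C)(CC=C(C)C)C(=O)OC | intermediate
11 | (4S)-4-benzyl-3-propanoyl-1,3-oxazolidin-2-one | CCC(=O)N1[C@@H](Cc2ccccc2)COC1=O | starting material
12 | acetaldehyde | CC=O | starting material
13 | (4S)-4-benzyl-3-[(2S,3R)-3-hydroxy-2-methylbutanoyl]-1,3-oxazolidin-2-one | C[C@@H](O)[C@H](C)C(=O)N1[C@@H](Cc2ccccc2)COC1=O | intermediate
14 | (2S,3R)-3-hydroxy-N-methoxy-N,2-dimethylbutanamide | C[C@@H](O)[C@H](C)C(=O)N(C)OC | intermediate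
15 | 3-phenylglutaric anhydride, 4-phenyloxane-2,6-dione | O=C1CC(c2ccccc2)CC(=O)O1 | starting material
16 | (3S)-5-methoxy-5-oxo-3-phenylpentanoic acid | OC(=O)C[C@@H](CC(=O)OC)c1ccccc1 | intermediate
17 | methyl (2S,4S)-2-[(4S,5R)-5-hydroxy-4-methyl-3-oxohex-1-yn-1-yl]-7-methyl-2-(3-methylbut-2-en-1-yl)-4-(prop-1-en-2-yl)oct-6-enoate | C=C(C)[C@@H](CC=C(C)C)C[C@](C#CC(=O)[C@@H](C)[C@@H](C)O)(CC=C(C)C)C(=O)OC | intermediate
18 | methyl (2S,4S)-2-[(4S,5R)-5-{[(3R)-5-methoxy-5-oxo-3-phenylpentanoyl]oxy}-4-methyl-3-oxohex-1-yn-1-yl]-7-methyl-2-(3-methylbut-2-en-1-yl)-4-(prop-1-en-2-yl)oct-6-enoate (benzylic descriptor differs from 16 by ranking only) | C=C(C)[C@@H](CC=C(C)C)C[C@](C#CC(=O)[C@@H](C)[C@@H](C)OC(=O)C[C@@H](CC(=O)OC)c1ccccc1)(CC=C(C)C)C(=O)OC | intermediate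
19 | methyl (2S,4S)-2-{(2R,3S)-5-[(3S)-5-methoxy-5-oxo-3-phenylpentanoyl]-2,3-dimethyl-4-oxo-3,4-dihydro-2H-pyran-6-yl}-7-methyl-2-(3-methylbut-2-en-1-yl)-4-(prop-1-en-2-yl)oct-6-enoate | C=C(C)[C@@H](CC=C(C)C)C[C@](CC=C(C)C)(C(=O)OC)C1=C(C(=O)C[C@@H](CC(=O)OC)c2ccccc2)C(=O)[C@@H](C)[C@@H](C)O1 | intermediate
20 | methyl (3S)-3-{(2R,3S,8S)-5-hydroxy-2,3-dimethyl-8-(3-methylbut-2-en-1-yl)-8-[(2S)-5-methyl-2-(prop-1-en-2-yl)hex-4-en-1-yl]-4,7-dioxo-3,4,7,8-tetrahydro-2H-chromen-6-yl}-3-phenylpropanoate | C=C(C)[C@@H](CC=C(C)C)C[C@]1(CC=C(C)C)C(=O)C([C@@H](CC(=O)OC)c2ccccc2)=C(O)C2=C1O[C@H](C)[C@H](C)C2=O | intermediate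
21 | (3S)-3-{(2R,3S,8S)-5-hydroxy-2,3-dimethyl-8-(3-methylbut-2-en-1-yl)-8-[(2S)-5-methyl-2-(prop-1-en-2-yl)hex-4-en-1-yl]-4,7-dioxo-3,4,7,8-tetrahydro-2H-chromen-6-yl}-3-phenylpropanoic acid | C=C(C)[C@@H](CC=C(C)C)C[C@]1(CC=C(C)C)C(=O)C([C@@H](CC(=O)O)c2ccccc2)=C(O)C2=C1O[C@H](C)[C@H](C)C2=O | target

Total step count: 13. Longest linear sequence: 10 steps (1, 2, 3, 4, 5, 6, 10, 11, 12, 13).

Steps most likely to fail

Step 12. Three processes may go wrong. Phosphine addition at the hindered C8a may be too slow. Beta-elimination of the acyloxy group may outrun the acyl transfer from an alkyl ester. Configuration at C3 may be lost in the base stage.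
- The fallback uses known reactions, runs stepwise, and puts nitrogen in place of phosphorus as the leaving group on C8a.
- It sets out from 17 and 16 and comes back at 19, which is then isolated and closed to 20 with LiN(SiMe3)2 in a separate flask.
- 17 is silylated (Et3SiCl, imidazole, CH2Cl2) to the triethylsilyl ether F1.
- Pyrrolidine adds to the ynone (aza-Michael addition, EtOH, rt) to give the beta-pyrrolidino enone F2.
- 16 is turned under neutral conditions with 1-chloro-N,N,2-trimethylprop-1-en-1-amine into the acid chloride F3.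
- F2 is acylated at C4a by F3 (pyridine, CH2Cl2, 0 °C; C-acylation of a tertiary enaminone) to the diacyl enamine F4.
- HF·pyridine in THF removes the silyl group, and O1 then displaces pyrrolidine from C8a to give 19.

Step 4. Enolisation of the hindered alpha carbon may be incomplete, or facial selectivity in the attack of prenyl bromide on the dianion may be poor.
- The fallback replaces the carbinol relay by a removable amino acid auxiliary.
- It sets out from 4 and comes back at 8, so that steps 3 to 5 are bypassed.
- 4 is condensed with D-valine tert-butyl ester (cat. BF3·OEt2, toluene, Dean–Stark trap) to the hydrogen-bonded Z enamino ester F5.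
- Lithiation with LiN(i-Pr)2 in toluene follows, with a donor additive. The additive (hexamethylphosphoramide or THF) decides which face stays open, and the one that gives S at the quaternary carbon is kept.
- Alkylation with 6 gives the alkylated imine F6, which dilute aqueous acid hydrolyses on work-up to 8.

Step 11. Base-induced beta-elimination of the newly formed acyloxy ynone may occur, or DMAP may trigger ring closure of the hydroxy ynone before acylation.
- The fallback changes the order of bond formation and makes the ester before the ynone exists.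
- It sets out from 14 and 16 and comes back at 18.
- 14 is esterified with 16 (DCC, DMAP, CH2Cl2) at the amide stage, where the alpha proton is far less acidic and no alkyne is present. This gives the ester amide F7.
- The lithium acetylide of 10 (LiN(i-Pr)2, THF, −78 °C) is then added to F7. Chelation should let the N-methoxy-N-methylamide react ahead of the two alkyl esters, and an AcOH quench gives 18.

Further compounds
F1 | step 12 | triethylsilyl ether of 17 | C=C(C)[C@@H](CC=C(C)C)C[C@](C#CC(=O)[C@@H](C)[C@@H](C)O[Si](CC)(CC)CC)(CC=C(C)C)C(=O)OC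
F2 | step 12 | methyl (2S,4S)-7-methyl-2-[(4S,5R)-4-methyl-3-oxo-1-(pyrrolidin-1-yl)-5-(triethylsilyloxy)hex-1-en-1-yl]-2-(3-methylbut-2-en-1-yl)-4-(prop-1-en-2-yl)oct-6-enoate | C=C(C)[C@@H](CC=C(C)C)C[C@](CC=C(C)C)(C(=O)OC)C(=CC(=O)[C@@H](C)[C@@H](C)O[Si](CC)(CC)CC)N1CCCC1
F3 | step 12 | methyl (3R)-5-chloro-5-oxo-3-phenylpentanoate | ClC(=O)C[C@@H](CC(=O)OC)c1ccccc1
F4 | step 12 | diacyl enamine, F2 acylated at the enamine alpha carbon by F3 | C=C(C)[C@@H](CC=C(C)C)C[C@](CC=C(C)C)(C(=O)OC)C(N1CCCC1)=C(C(=O)C[C@@H](CC(=O)OC)c1ccccc1)C(=O)[C@@H](C)[C@@H](C)O[Si](CC)(CC)CC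
F5 | step 4 | Z enamino ester of 4 and D-valine tert-butyl ester | C=C(C)[C@@H](CC=C(C)C)C/C(C(=O)OC)=C(\C)N[C@H](C(C)C)C(=O)OC(C)(C)C
F6 | step 4 | prenylated imine, D-valine tert-butyl ester imine of 8 | C=C(C)[C@@H](CC=C(C)C)C[C@](CC=C(C)C)(C(=O)OC)C(C)=N[C@H](C(C)C)C(=O)OC(C)(C)C
F7 | step 11 | (2R,3S)-4-[methoxy(methyl)amino]-3-methyl-4-oxobutan-2-yl methyl (3R)-3-phenylpentanedioate | CON(C)C(=O)[C@@H](C)[C@@H](C)OC(=O)C[C@@H](CC(=O)OC)c1ccccc1
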